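Late in Saturday's flask, at 8.00 d, G read 76.3 %, and I took the rest, 23.7 %, as the most that Q could hold. One Q counts two, so at most about 11.8 % of the X had gone that way. Each X passes a fork: on J it becomes Z, which with L on E becomes G, or it meets a G and takes that G into Q. The odds of the side road are G/(S·J), where S, the selectivity factor, says how much better J catches X than G does.

| setting | Friday's | Sunday's | Saturday's | larch | elm | birch | cedar |
|---|---|---|---|---|---|---|---|
| X | 32 mM | 32 mM | 32 mM | 32 mM | 32 mM (fed, over 4.80 d) | 32 mM | 32 mM |
| L | 57.6 mM | 57.6 mM | 57.6 mM | 57.6 mM (fed, over 4.80 d) | 57.6 mM | 57.6 mM | 57.6 mM |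
| J | 3.2 mM | 2.1 mM | 4.8 mM | 3.2 mM | 3.2 mM | 3.2 mM | 3.2 mM |
| E | 0.32 mM | 0.32 mM | 0.32 mM | 0.32 mM | 0.32 mM | 0.32 mM | 0.32 mM |
| remark | run made earlier | run made earlier | run made earlier | a stirred flask in which L is dosed at a steady rate over 4.80 d without added volume, worked up at 6.0 d | all but X at the start; X goes in evenly over 4.80 d, the run ends at 6.0 d | everything together in a closed stirred flask, run for 6.0 d | a single well-mixed tank run continuously and read at steady state, 6.0 d in it on average |
| time |  |  |  | 6.0 d | 6.0 d | 6.0 d |  |

| run | time / d | G / % |
|---|---|---|
| Friday's | 0.500 | 3.1 |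
| Friday's | 0.833 | 9.2 |
| Friday's | 1.67 | 24.7 |
| Friday's | 3.00 | 41.6 |
| Friday's | 6.00 | 60.6 |
| Sunday's | 0.625 | 3.7 |
| Sunday's | 1.04 | 8.7 |
| Sunday's | 2.08 | 21.4 |
| Sunday's | 4.00 | 36.9 |
| Sunday's | 8.00 | 51.8 |
| Saturday's | 1.25 | 22.3 |
| Saturday's | 3.00 | 52.9 |
| Saturday's | 4.00 | 61.6 |
| Saturday's | 6.00 | 72.7 |
| Saturday's | 8.00 | 76.3 |

(readings scatter by 0.5 percentage points)

- percentages count the X that a species holds: one Q counts as two
- the stated concentrations are those of everything mixed, before any reaction; amounts are the same in each set-up
- what may be going on: X + J -> J + Z; L + E + Z -> E + G; X + G -> Q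
- the feed brings no volume worth counting
- the earlier runs were made in a closed, stirred flask

- the set-up with the highest amount of G at the outlet or at the end, in percent of the X put in ("none" if the first two lie within 2 percentage points) (larch / elm / birch / cedar / none)
- amount of G at the outlet or at the end, in percent of the X put in, larch
- amount of G at the outlet or at the end, in percent of the X put in, elm
- amount of G at the outlet or at the end, in percent of the X put in, birch
- amount of G at the outlet or at the end, in percent of the X put in, cedar

Taking that limit as the value, I put Saturday's odds at about 0.134. As a rough stand-in for the G an average X met, I used that flask's first reading, 22.3 % at 1.25 d, or 7.14 mM. With 4.8 mM of J this gave S = 11.1. At 3.2 mM of J that gives 35.4 mM as the even level, the concentration of G at which an X is as likely to go to Q as to Z, and this lies above the whole charge of 32 mM.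

So which set-up keeps G lowest while X passes? Birch repeats Friday's recipe, so I expected about 60.6 %, with odds near 0.223 at 1.67 d. In larch 34.8 % of the L would be in by then, so I expected X to meet less G there. Each X spared saves two counts of G, while Z held back costs one, so I put larch first.

Would elm or cedar compete? The average X in elm enters at 2.40 d and has 3.60 d left, less than birch's 6.0 d. In cedar, 63.2 % of what enters leaves younger than the average. I put both below birch.

The forecast, reasoning that “L dosing adds lag and leaves more Z at the end”, gave larch 58 %, elm 40 %, birch 60.6 % and cedar 39 %, with birch first where I had larch.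

The flasks gave larch 65.1 %, elm 41.5 %, birch 60.4 % and cedar 30.7 %, so larch came first.

    X + J → J + Z (k = 0.103 M⁻¹ min⁻¹)
    L + E + Z → E + G (k = 35.3 M⁻² min⁻¹)
    X + G → Q (k = 0.00995 M⁻¹ min⁻¹)

Larch ended with 18.8 % as Q against 30.1 % in birch, though it still held 13.5 % as Z against 7.36 %. At steady state cedar holds a single G level, 9.84 mM, so against the even level its odds came to about 0.278, a chance of 21.8 % for each X that reacted. With 78.7 % of the X reacted and each Q counting two, that makes 34.2 % as Q, and the tank held 36.0 %.

The numbers in the tables come from a simulation with constants of no real substance.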